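Readings and results are simulated for an exercise.

In this closed, stirred vessel a single-handed catalyst works on a racemic substrate while coupling partner is consumed.

- ash: left-handed substrate 0.50 M; right-handed substrate 0.50 M; coupling partner 1.2 M; protic impurity 10 mM; free catalyst 1 mM; stray impurity 0.29 mM; run made earlier
- flask: left-handed substrate 0.50 M; coupling partner 0.600 M; protic impurity 10.0 mM; free catalyst 1.0 mM; stray impurity 0.29 mM; right-handed substrate 0.50 M; time 8.0 h

- ash (time / min: left-handed product / %, right-handed product / %, left-handed substrate / %): 8.00: 0.4, 6.2, 49.3; 15.0: 3.0, 11.3, 48.7; 25.0: 2.7, 14.7, 45.5; 30.0: 4.3, 18.0, 48.8; 40.0: 4.2, 22.7, 45.5; 50.0: 4.0, 24.5, 45.0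

(scatter of a reading: 1 percentage point)

- free catalyst is single-handed; left-handed substrate and right-handed substrate are mirror images of each other, charged as a racemate, each of them at the stated concentration
- the numbers in the tables scatter by 1 percentage point (one standard deviation)
- what may be going on: free catalyst + left-handed substrate <-> catalyst intermediate A; free catalyst + right-handed substrate <-> catalyst intermediate B; coupling partner + catalyst intermediate A -> free catalyst + left-handed product; coupling partner + catalyst intermediate B -> free catalyst + right-handed product; coupling partner + protic impurity -> quenched reagent; 2 coupling partner -> homo dimer; free catalyst + stray impurity -> spent catalyst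
- an excess is the difference of the two amounts in percent of their sum
- an excess is below zero if the other one leads

- excess of left-handed product over right-handed product in the product at 25 min
- excess of left-handed product over right-handed product in the product at 8.0 h
- part of the left-handed substrate and right-handed substrate charged together that has reacted at 8.0 h

Before I reckon anything I ask which charge has to be known well. The protic impurity costs 1.00% of the substrate charge in coupling partner, and a reading scatters by 1 percentage point, so I let it go. The stray impurity stands at 29.0% of the catalyst, the same in the ash run, so the ash readings already carry it, and it bears on pace without taking coupling partner. The clock matters little, because this flask runs 9.60 times as long as the last ash reading with half the coupling partner, and the ash run had reacted 28.5% by then, at an excess of −71.9%. I want the coupling partner charge well known, since I expect it to be the limiting reagent, less of it being charged than of both substrates together, and its concentration to set the rate. The homo dimer takes two coupling partner per turn and no reading shows it, so a point of partner need not be a point of conversion. So my number is 59.0%: this is the partner budget, the coupling partner charged less the protic impurity, as a fraction of both substrates charged together. I commit to conversion below it.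

The forecast says −74%, −63% and 43% reacted, noting “Dimer loss is unmeasured”.

This flask gives −72.3%, −67.4% and 36.1% reacted, with coupling partner at 0.85% of its charge.

    free catalyst + left-handed substrate ⇌ catalyst intermediate A (K = 0.870 L mol⁻¹, k = 640 L mol⁻¹ min⁻¹)
    free catalyst + right-handed substrate ⇌ catalyst intermediate B (K = 19.0 L mol⁻¹, k = 513 L mol⁻¹ min⁻¹)
    coupling partner + catalyst intermediate A → free catalyst + left-handed product (k = 32.3 L mol⁻¹ min⁻¹)
    coupling partner + catalyst intermediate B → free catalyst + right-handed product (k = 11.9 L mol⁻¹ min⁻¹)
    coupling partner + protic impurity → quenched reagent (k = 2.29 L mol⁻¹ min⁻¹)
    2 coupling partner → homo dimer (k = 0.0104 L mol⁻¹ min⁻¹)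
    free catalyst + stray impurity → spent catalyst (k = 1810 L mol⁻¹ min⁻¹)

At 0.897 h in this flask the step to right-handed product takes coupling partner at 1.3 times the pace of the path to homo dimer, against 58 times at 8.00 h, and the homo dimer holds 22.5% of the charge out of the budget of 59.0%. The neighbour charged with 1.5 M of coupling partner has a budget of 149%, puts 87.1% into homo dimer, and ends at 60.9% reacted.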